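**Strategy.** Atoms are numbered as in longipinane: C1 ketone, C2=C3, cyclobutane C4–C5–C11–C10, seven-membered ring C5–C6–C7–C8–C9–C10–C11. The route exploits the 7,9-dioxygenated C7–C8–C9 segment of this ring, flanked by quaternary C6 and C10, which is a masked cycloheptane-1,3-dione. The dione is made by one-carbon ring enlargement of a six-membered acyloin enediol ring (C5–C6–C7–C9–C10–C11): C8 is added as a cyclopropane carbon and FeCl3 cleaves the C7–C9 bond, which gives the seven-membered ring and both carbonyl groups in one operation. The precursor is a terpene-derived, cis-fused 1,2-bis(silyloxy)bicyclo[4.1.0]heptane; the dione dianion then closes the cyclobutane.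

Key step: step 8

Remark: (1S,4R)-p-mentha-2,8-dien-1-ol (hydroxyl cis to the isopropenyl group) is taken as a commercial chiral-pool material; compounds 7–16 are mixtures of epimers at C10, which converge in step 10.

Step 1
Reactants: 1 (1S,4R)-p-mentha-2,8-dien-1-ol; 2 2-methylpropanoyl chloride
Product: 3 (1S,4R)-1-methyl-4-(prop-1-en-2-yl)cyclohex-2-en-1-yl 2-methylpropanoate
Conditions: Et3N, DMAP (0.2 equiv), CH2Cl2, 0 °C → rt
Reagents that add atoms: none
Why: DMAP-catalysed O-acylation of the tertiary allylic alcohol runs under basic conditions that avoid ionisation, and no stereocentre is touched.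

Step 2
Reactants: 3 allylic isobutyrate
Product: 6 2-methyl-2-[(1S,6R)-3-methyl-6-(prop-1-en-2-yl)cyclohex-2-en-1-yl]propanoic acid, via silyl ketene acetal 4 (not isolated), via trimethylsilyl ester 5 (not isolated)
Conditions: LDA, THF, −78 °C; TMSCl; −78 → 60 °C; 1 M HCl work-up
Reagents that add atoms: none
Why: Ireland–Claisen rearrangement, in which the suprafacial [3,3] shift across the ring allyl unit forms the C5–C6 bond (quaternary C6) on the face of the departing C3–O bond, i.e. cis to the isopropenyl group on C11, and moves the ring alkene to C3=C4.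

Step 3
Reactants: 6 dienoic acid
Product: 8 2-[6-(1-hydroxypropan-2-yl)-3-methylcyclohex-2-en-1-yl]-2-methylpropanoic acid (ring substituents cis as in 6), via bis-borane adduct 7 (not isolated)
Conditions: 9-BBN (2.5 equiv), THF, 0 °C → rt; then NaOH, H2O2, 0 °C
Reagents that add atoms: hydrogen peroxide OO
Why: Brown hydroboration–oxidation, in which 9-BBN adds anti-Markovnikov to the 1,1-disubstituted isopropenyl group only and spares the trisubstituted ring alkene; the new C10 stereocentre forms as an inconsequential epimer mixture because C10 is enolised in step 10.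

Step 4
Reactants: 8 hydroxy acid
Product: 10 2-[6-(1-carboxyethyl)-3-methylcyclohex-2-en-1-yl]-2-methylpropanoic acid, via aldehyde acid 9 (not isolated)
Conditions: CrO3, H2SO4, acetone, 0 °C
Reagents that add atoms: water O
Why: Jones oxidation takes the primary alcohol through the aldehyde hydrate to the acid without touching the trisubstituted alkene, and no stereocentre is set.

Step 5
Reactants: 10 diacid
Product: 11 dimethyl ester of 10
Conditions: MeI, K2CO3, DMF, rt
Reagents that add atoms: iodomethane CI
Why: SN2 O-alkylation of both carboxylates is insensitive to the hindrance of the α-quaternary acid, and no stereocentre is set.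

Step 6
Reactants: 11 dimethyl diester
Product: 12 cis-fused 1,1,4,7-tetramethyl-2,3-bis(trimethylsilyloxy)-1,4,4a,5,6,8a-hexahydronaphthalene
Conditions: Na (4.4 equiv), TMSCl (4.5 equiv), toluene, reflux
Reagents that add atoms: chlorotrimethylsilane C[Si](C)(C)Cl
Why: Rühlmann acyloin condensation, in which sodium couples the two ester carbons (C7–C9) in a six-membered ring closure and TMSCl traps the enediolate; the cis ring substituents of 11 make the new ring cis-fused.

Step 7
Reactants: 12 bis(silyloxy)cyclohexene
Product: 13 C8 cyclopropane of 12 (1,2-bis(trimethylsilyloxy)bicyclo[4.1.0]heptane cis-fused to the methylcyclohexene)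
Conditions: Et2Zn (1.5 equiv), CH2I2 (1.5 equiv), CH2Cl2, 0 °C → rt
Reagents that add atoms: diiodomethane ICI
Why: Furukawa–Simmons–Smith cyclopropanation, in which the zinc carbenoid adds fastest to the electron-rich enediol bis(silyl ether) and delivers C8 across C7=C9; the two new stereocentres are destroyed in step 8.

Step 8
Reactants: 13 bis(silyloxy)cyclopropane
Product: 14 cis-fused 3,5,5,9-tetramethyl-1,2,4a,5,9,9a-hexahydro-6H-benzo[7]annulene-6,8(7H)-dione (4,10-secolongipin-3-ene-7,9-dione)
Conditions: FeCl3 (2.3 equiv), DMF, 0 °C → rt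
Reagents that add atoms: none
Why: FeCl3 converts one silyloxy group into an iron(III) cyclopropanolate, which undergoes homolytic scission of the internal C7–C9 bond to give one ketone and an α-silyloxy radical at the other oxygenated carbon; a second FeCl3 oxidises this radical and the silyl group is lost to give the second ketone. The closest known reaction is the Saegusa–Ito FeCl3 ring enlargement of 1-silyloxybicyclo[n.1.0]alkanes and its 1,2-bis(silyloxy) variant that gives cycloalkane-1,3-diones. No ring is closed: the seven-membered ring C5–C6–C7–C8–C9–C10–C11 arises by cleavage of the zero-atom bridge of the bicyclo[4.1.0]heptane, so the six-membered ring C5–C6–C7–C9–C10–C11 grows by C8. No stereocentre is created; C7 and C9 become sp2 and C10 stays an epimer mixture. The step needs cleavage of the internal bond and not of a C–C8 bond, which is secured because only that scission gives an oxygen-stabilised tertiary radical. The remote ring alkene should stay intact because oxidation of that radical by Fe(III) is expected to outpace 5-exo addition.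

Step 9
Reactants: 14 bicyclic enedione
Product: 15 3,4-epoxide of 14 (oxygen trans to the C5–C6 and C11–C10 bonds)
Conditions: mCPBA (1.1 equiv), NaHCO3, CH2Cl2, 0 °C
Reagents that add atoms: 3-chloroperoxybenzoic acid OOC(=O)c1cccc(Cl)c1
Why: Prilezhaev epoxidation from the face anti to the axial C11–C10 bond (C6 on C5 sits equatorial), which sets C3 and C4 so that the oxygen is antiperiplanar to the later incoming C10.

Step 10
Reactants: 15 epoxy dione
Product: 17 3-hydroxylongipinane-7,9-dione (tertiary OH anti to C10), via dilithium dianion 16 (not isolated)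
Conditions: LDA (2.3 equiv), THF, −78 → 0 °C, then 40 °C; aq NH4Cl
Reagents that add atoms: none
Why: Intramolecular enolate alkylation by 4-exo-tet, trans-diaxial (Fürst–Plattner) epoxide opening, in which the β-diketone dianion reacts at its only γ-carbon C10 (planar, so both C10 epimers converge) and attacks the secondary epoxide carbon C4 with inversion; the seven-membered ring tether fixes C10, and C4 and C3 follow from the epoxide.

Step 11
Reactants: 17 hydroxy dione
Product: 18 (9R)-3,9-dihydroxylongipinan-7-one
Conditions: (S)-2-methyl-CBS-oxazaborolidine (0.3 equiv), BH3·SMe2, THF, −30 °C; MeOH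
Reagents that add atoms: none
Why: Corey–Bakshi–Shibata reduction gives the (9R)-carbinol under reagent control with the quaternary carbon as the large group; the C9 carbonyl next to the tied-back cyclobutane carbon should be less hindered than the C7 carbonyl next to the gem-dimethyl carbon.

Step 12
Reactants: 18 β-hydroxy ketone; 19 3-methylbutanal
Product: 21 (7R,9R)-3,7-dihydroxylongipinan-9-yl 3-methylbutanoate, via hemiacetal 20 (not isolated)
Conditions: SmI2 (0.3 equiv), 19 (5 equiv), THF, −10 °C
Reagents that add atoms: none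
Why: Evans–Tishchenko reduction, in which the samarium-bound hemiacetal on O-9 transfers hydride intramolecularly to C7 on the face of O-9; this gives the 7,9-trans (anti) diol with (7R) configuration and leaves the oxidised aldehyde as the isovalerate on O-9, so the two oxygens are differentiated without protecting groups.

Step 13
Reactants: 21 hydroxy isovalerate; 22 3-methylbut-2-enoyl chloride
Product: 23 (7R,9R)-3-hydroxy-9-(3-methylbutanoyloxy)longipinan-7-yl 3-methylbut-2-enoate
Conditions: pyridine, DMAP (0.1 equiv), CH2Cl2, 0 °C → rt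
Reagents that add atoms: none
Why: DMAP-catalysed acylation esterifies the secondary C7 hydroxyl while the tertiary C3 hydroxyl does not react, and no stereocentre is set.

Step 14
Reactants: 23 tertiary alcohol diester
Product: 25 (7R,9R)-9-(3-methylbutanoyloxy)longipin-2-en-7-yl 3-methylbut-2-enoate, via chlorosulfite 24 (not isolated)
Conditions: SOCl2, pyridine, −20 → 0 °C
Reagents that add atoms: none
Why: E2 dehydration through the chlorosulfite removes the C2 hydrogen anti to the C3–O bond to give the endocyclic (Zaitsev) alkene; the bridgehead C4–H is excluded by Bredt's rule and the basic medium suppresses the cyclobutylcarbinyl cation.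

Step 15
Reactants: 25 longipin-2-ene diester
Product: 26 (4R,5S,7R,9R,10R,11R)-9-(3-methylbutanoyloxy)-1-oxolongipin-2-en-7-yl 3-methylbut-2-enoate (target)
Conditions: CrO3, 3,5-dimethylpyrazole, CH2Cl2, −20 °C
Reagents that add atoms: chromium trioxide O=[Cr](=O)=O
Why: Allylic C–H oxidation with the CrO3–3,5-dimethylpyrazole complex (as in α-pinene to verbenone) converts the only allylic methylene, C1, into the enone carbonyl, while the bridgehead C4–H and the methyl groups are unreactive and no stereocentre is affected.

**Compound list**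

1 | (1S,4R)-1-methyl-4-(prop-1-en-2-yl)cyclohex-2-en-1-ol | C[C@@]1(O)C=C[C@H](C(C)=C)CC1 | starting material
2 | 2-methylpropanoyl chloride | CC(C)C(Cl)=O | starting material
3 | (1S,4R)-1-methyl-4-(prop-1-en-2-yl)cyclohex-2-en-1-yl 2-methylpropanoate | C[C@@]1(OC(=O)C(C)C)C=C[C@H](C(C)=C)CC1 | intermediate
4 | trimethylsilyl ketene acetal of 3 | C[C@@]1(OC(O[Si](C)(C)C)=C(C)C)C=C[C@H](C(C)=C)CC1 | intermediate
5 | trimethylsilyl ester of 6 | C[Si](C)(C)OC(=O)C(C)(C)[C@H]1C=C(C)CC[C@H]1C(C)=C | intermediate
6 | 2-methyl-2-[(1S,6R)-3-methyl-6-(prop-1-en-2-yl)cyclohex-2-en-1-yl]propanoic acid | OC(=O)C(C)(C)[C@H]1C=C(C)CC[C@H]1C(C)=C | intermediate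
7 | bis(9-BBN) adduct of 6 (B-alkyl at the former =CH2 carbon, acyloxyborane at the carboxyl) | O=C(OB1C2CCCC1CCC2)C(C)(C)[C@H]3C=C(C)CC[C@H]3C(C)CB4C5CCCC4CCC5 | intermediate
8 | 2-[6-(1-hydroxypropan-2-yl)-3-methylcyclohex-2-en-1-yl]-2-methylpropanoic acid (ring substituents cis, C10 epimers) | OC(=O)C(C)(C)[C@H]1C=C(C)CC[C@H]1C(C)CO | intermediate
9 | 2-methyl-2-[3-methyl-6-(1-oxopropan-2-yl)cyclohex-2-en-1-yl]propanoic acid | OC(=O)C(C)(C)[C@H]1C=C(C)CC[C@H]1C(C)C=O | intermediate
10 | 2-[6-(1-carboxyethyl)-3-methylcyclohex-2-en-1-yl]-2-methylpropanoic acid | OC(=O)C(C)(C)[C@H]1C=C(C)CC[C@H]1C(C)C(O)=O | intermediate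
11 | dimethyl ester of 10 | COC(=O)C(C)(C)[C@H]1C=C(C)CC[C@H]1C(C)C(=O)OC | intermediate
12 | cis-fused 1,1,4,7-tetramethyl-2,3-bis(trimethylsilyloxy)-1,4,4a,5,6,8a-hexahydronaphthalene | CC1C(O[Si](C)(C)C)=C(O[Si](C)(C)C)C(C)(C)[C@H]2C=C(C)CC[C@@H]12 | intermediate
13 | C8 cyclopropane of 12 (1,2-bis(trimethylsilyloxy)bicyclo[4.1.0]heptane unit) | CC1C2(O[Si](C)(C)C)CC2(O[Si](C)(C)C)C(C)(C)[C@H]3C=C(C)CC[C@@H]13 | intermediate
14 | cis-fused 3,5,5,9-tetramethyl-1,2,4a,5,9,9a-hexahydro-6H-benzo[7]annulene-6,8(7H)-dione | CC1C(=O)CC(=O)C(C)(C)[C@H]2C=C(C)CC[C@@H]12 | intermediate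
15 | 3,4-epoxide of 14 (oxygen trans to the ring-fusion bonds to C6 and C10) | CC1C(=O)CC(=O)C(C)(C)[C@H]2[C@@H]3O[C@]3(C)CC[C@@H]12 | intermediate
16 | dilithium C8/C10 dianion of 15 | [Li+].[Li+].CC1=C([O-])C=C([O-])C(C)(C)[C@H]2[C@@H]3O[C@]3(C)CC[C@@H]12 | intermediate
17 | 3-hydroxylongipinane-7,9-dione | O=C1CC(=O)[C@@]2(C)[C@@H]3CC[C@@](C)(O)[C@H]2[C@@H]3C1(C)C | intermediate
18 | (9R)-3,9-dihydroxylongipinan-7-one | O=C1C[C@@H](O)[C@@]2(C)[C@@H]3CC[C@@](C)(O)[C@H]2[C@@H]3C1(C)C | intermediate
19 | 3-methylbutanal | CC(C)CC=O | starting material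
20 | O-9 hemiacetal of 18 with 19 | O=C1C[C@@H](OC(O)CC(C)C)[C@@]2(C)[C@@H]3CC[C@@](C)(O)[C@H]2[C@@H]3C1(C)C | intermediate
21 | (7R,9R)-3,7-dihydroxylongipinan-9-yl 3-methylbutanoate | O[C@@H]1C[C@@H](OC(=O)CC(C)C)[C@@]2(C)[C@@H]3CC[C@@](C)(O)[C@H]2[C@@H]3C1(C)C | intermediate
22 | 3-methylbut-2-enoyl chloride | CC(C)=CC(Cl)=O | starting material
23 | (7R,9R)-3-hydroxy-9-(3-methylbutanoyloxy)longipinan-7-yl 3-methylbut-2-enoate | CC(C)=CC(=O)O[C@@H]1C[C@@H](OC(=O)CC(C)C)[C@@]2(C)[C@@H]3CC[C@@](C)(O)[C@H]2[C@@H]3C1(C)C | intermediate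
24 | C3 chlorosulfite of 23 | CC(C)=CC(=O)O[C@@H]1C[C@@H](OC(=O)CC(C)C)[C@@]2(C)[C@@H]3CC[C@@](C)(OS(Cl)=O)[C@H]2[C@@H]3C1(C)C | intermediate
25 | (7R,9R)-9-(3-methylbutanoyloxy)longipin-2-en-7-yl 3-methylbut-2-enoate | CC(C)=CC(=O)O[C@@H]1C[C@@H](OC(=O)CC(C)C)[C@@]2(C)[C@@H]3CC=C(C)[C@H]2[C@@H]3C1(C)C | intermediate
26 | (4R,5S,7R,9R,10R,11R)-9-(3-methylbutanoyloxy)-1-oxolongipin-2-en-7-yl 3-methylbut-2-enoate | CC(C)=CC(=O)O[C@@H]1C[C@@H](OC(=O)CC(C)C)[C@@]2(C)[C@@H]3C(=O)C=C(C)[C@H]2[C@@H]3C1(C)C | target

**Step count and risks**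

Total step count: 15. Longest linear sequence: 15 steps (from 1).

The three steps most likely to fail:

Step 10. The tertiary carbanion terminus of the dianion may be too slow in the 4-exo epoxide opening, so that base-induced isomerisation of the epoxide to an allylic alcohol, or attack through the central carbon, takes over. The fallback closes the cyclobutane before the ring enlargement with a more nucleophilic ester enolate; it sets out from 11 and comes back at 17. Epoxidation of 11 (mCPBA) should give the epoxy diester F1. LDA (1.1 equiv) can form only the propanoate enolate at C10, because the C6 ester has no α-hydrogen. This enolate should open the epoxide at C4 in a Stork-type 4-exo cyclisation to the bicyclo[3.1.1]heptane hydroxy diester F2, with the bulkier ester group expected on the exo face towards C6. Acyloin condensation (Na, TMSCl, which also silylates the tertiary hydroxyl) should then give the tris(silyl ether) F3. Et2Zn/CH2I2 should give the cyclopropane F4, and FeCl3 in DMF with acidic work-up should deliver 17. The FeCl3 ring enlargement stays the key step, now on the tricycle.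

Step 11. Hydride may be delivered to the C7 carbonyl instead of C9, because the two neopentyl ketones are not differentiated strongly enough. The fallback reverses the order in which the two esters are installed; it sets out from 17 and comes back at 23. The catalyst imposes the same local sense at either carbonyl, so the regioisomeric (7R)-hydroxy ketone F5 is equally productive. Evans–Tishchenko reduction of F5 with 3-methylbut-2-enal should place the senecioate on O-7 while reducing C9 trans, giving the 9-hydroxy 7-senecioate F6. Acylation of F6 with 3-methylbutanoyl chloride (pyridine, DMAP) should give 23.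

Step 14. Elimination of the pinan-2-ol-type tertiary alcohol may run towards the methyl group, or through ionisation and Wagner–Meerwein shift of the cyclobutylcarbinyl cation. The fallback replaces kinetic regiocontrol by a thermodynamic funnel; it sets out from 23 and comes back at 25. Elimination is run without regiocontrol under non-ionising conditions (Martin sulfurane, CH2Cl2, rt). The exocyclic 3(12)-methylene isomer F7 formed beside 25 is then isomerised with a ruthenium hydride catalyst (RuHCl(CO)(PPh3)3, toluene, 80 °C) to the endocyclic alkene 25, which is the more stable isomer in pinene-type systems.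

Further compounds
F1 | step 10 | 3,4-epoxide of diester 11 (oxygen trans to both ring substituents) | COC(=O)C(C)[C@@H]1CC[C@@]2(C)O[C@H]2[C@@H]1C(C)(C)C(=O)OC
F2 | step 10 | methyl 2-hydroxy-7-(1-methoxy-2-methyl-1-oxopropan-2-yl)-2,6-dimethylbicyclo[3.1.1]heptane-6-carboxylate (C4–C10 bond closed, esters on the same face) | COC(=O)[C@@]1(C)[C@@H]2CC[C@@](C)(O)[C@H]1[C@@H]2C(C)(C)C(=O)OC
F3 | step 10 | 3,7,9-tris(trimethylsilyloxy)-8-norlongipin-7(9)-ene | C[Si](C)(C)OC1=C(O[Si](C)(C)C)[C@@]2(C)[C@@H]3CC[C@@](C)(O[Si](C)(C)C)[C@H]2[C@@H]3C1(C)C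
F4 | step 10 | C8 cyclopropane of F3 (7,9-cyclo-3,7,9-tris(trimethylsilyloxy)longipinane) | C[Si](C)(C)OC12CC2(O[Si](C)(C)C)[C@@]2(C)[C@@H]3CC[C@@](C)(O[Si](C)(C)C)[C@H]2[C@@H]3C1(C)C
F5 | step 11 | (7R)-3,7-dihydroxylongipinan-9-one | O[C@@H]1CC(=O)[C@@]2(C)[C@@H]3CC[C@@](C)(O)[C@H]2[C@@H]3C1(C)C
F6 | step 11 | (7R,9R)-3,9-dihydroxylongipinan-7-yl 3-methylbut-2-enoate | CC(C)=CC(=O)O[C@@H]1C[C@@H](O)[C@@]2(C)[C@@H]3CC[C@@](C)(O)[C@H]2[C@@H]3C1(C)C
F7 | step 14 | (7R,9R)-9-(3-methylbutanoyloxy)longipin-3(12)-en-7-yl 3-methylbut-2-enoate | CC(C)=CC(=O)O[C@@H]1C[C@@H](OC(=O)CC(C)C)[C@@]2(C)[C@@H]3CCC(=C)[C@H]2[C@@H]3C1(C)C
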